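I count turnovers. In each flask a single-handed free catalyst, let out of the precatalyst, binds a substrate and passes it to the partner as product, and the left-handed and right-handed substrates compete for it.

common to all: left-handed substrate 0.25 M; right-handed substrate 0.25 M; partner 0.375 M
- larch: protic impurity 5 mM; precatalyst 12 mM; run made earlier
- elm: protic impurity 5 mM; precatalyst 130 mM; run made earlier
- autumn: protic impurity 5.00 mM; precatalyst 8.0 mM; time 2.0 min
- noon: protic impurity 5.00 mM; precatalyst 25 mM; time 2.0 min
- summer: protic impurity 5.00 mM; precatalyst 80 mM; time 2.0 min

- larch (time / s: left-handed product / %, right-handed product / %): 10.0: 0, 0; 20.0: 0, 1.0; 30.0: 0, 1.0; 40.0: 1.6, 0; 50.0: 0.4, 3.1; 60.0: 0, 0.1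
- elm (time / s: left-handed product / %, right-handed product / %): 10.0: 1.0, 0; 12.0: 0.8, 1.1; 20.0: 1.3, 0.1; 30.0: 1.8, 0; 50.0: 4.9, 0; 60.0: 7.8, 1.3

(each reading ± 1 percentage point)

- free catalyst is single-handed; left-handed substrate and right-handed substrate are mirror images of each other, charged as a racemate, each of them at the stated concentration
- the numbers in the tables scatter by 1 percentage point (one standard deviation)
- steps thought possible: free catalyst + right-handed substrate <-> catalyst intermediate B; partner + protic impurity -> quenched reagent; partner + catalyst intermediate B -> free catalyst + right-handed product; partner + catalyst intermediate A -> free catalyst + left-handed product; precatalyst -> free catalyst; free catalyst + left-handed substrate <-> catalyst intermediate A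
- an excess is the difference of the two amounts in percent of their sum
- "hardly changes" means that all values lie within two and a half points (for a concentration: within two and a half percent of the largest)

- excess of left-handed product over right-handed product at the end for autumn, noon, summer, in this order
- the course of these numbers from the first flask to the last (hardly changes / rises, then falls / falls, then rises / rises all the way / falls all the way)

Substrate and partner charges are the same in every flask, so I assume that product per catalyst charged follows one curve. At 60.0 s, elm shows 7.8% left-handed product, or 0.300 turnovers. Its reading rises 4.33 times from 30.0 s to 60.0 s, which is twice the time, so I let the count grow as time squared. That gives the end count, left-handed product made per catalyst charged by 2.0 min, of 1.20.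

Multiplied by the loading, this comes by my reckoning to 3.84% of the left-handed substrate's own charge in autumn, 12.0% in noon and 38.4% in summer. Averaged over the product made, I then reckon the left-handed substrate at 0.981 of its charge in autumn and 0.808 in summer. I take the right-handed substrate as unchanged and let right-handed product per left-handed follow right-handed over left-handed substrate, so I expect the shortfall of the excess from 100 % to grow 1.21 times between them. The excess itself I can't read: elm's right-handed reading at 60.0 s is 1.3% against a scatter of 1 percentage point.

The forecast gives 79.7%, 79.3% and 77.5%, hardly changes: the excess “sags slightly as left-handed substrate depletes”. Its left-handed conversion in summer is about 27 %, against my 38.4%.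

    free catalyst + right-handed substrate ⇌ catalyst intermediate B (K = 1.60 L mol⁻¹, k = 16.5 L mol⁻¹ s⁻¹)
    partner + protic impurity → quenched reagent (k = 1.11 L mol⁻¹ s⁻¹)
    partner + catalyst intermediate B → free catalyst + right-handed product (k = 0.0301 L mol⁻¹ s⁻¹)
    partner + catalyst intermediate A → free catalyst + left-handed product (k = 0.274 L mol⁻¹ s⁻¹)
    precatalyst → free catalyst (k = 0.00312 s⁻¹)
    free catalyst + left-handed substrate ⇌ catalyst intermediate A (K = 11.0 L mol⁻¹, k = 19.4 L mol⁻¹ s⁻¹)

The flasks give 96.6%, 96.4% and 95.8%: hardly changes, as forecast, but higher. Autumn ends with 2.05% left-handed product against 0.0356% right-handed, a product ratio of about 57.6. The shortfall grows 1.24 times from autumn to summer, where the end count gave 1.21. In noon, 1.20 turnovers on 25 mM of precatalyst reckon to 6.00% of the substrates charged as left-handed product, and noon holds 6.09%.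

The readings are calculated with constants of no real substance, noise included.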